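The constants used here stand for no real mixture.

A closed stirred flask and a flask dosed with substrate hold the same charge and look nearly alike, so the question is what the dosing changes.

| flask | substrate | coupling partner | second reagent | time | remark |
|---|---|---|---|---|---|
| gamma | 0.35 M | 0.420 M | 0.280 M | 10 min | everything together in a closed stirred flask, run for 10 min |
| zeta | 0.35 M (fed, over 10.0 min) | 0.420 M | 0.280 M | 10 min | a stirred flask in which substrate is dosed at a steady rate over 10.0 min without added volume, worked up at 10 min |
| epsilon | 0.35 M | 0.420 M | 0.280 M |  | one stirred flow tank at steady state, fed with the mixture as stated, mean residence time 10 min |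
| delta | 0.35 M | 0.420 M | 0.280 M | 10 min | a tube with plug flow, the mixed feed as stated, residence time 10 min |

- the set-up with the highest amount of intermediate at the outlet or at the end, in percent of the substrate put in ("none" if the first two lie within 2 percentage points) (gamma / zeta / epsilon / delta / none)
- amount of intermediate at the outlet or at the end, in percent of the substrate put in, gamma
- amount of intermediate at the outlet or at the end, in percent of the substrate put in, zeta
- amount of intermediate at the outlet or at the end, in percent of the substrate put in, epsilon
- amount of intermediate at the outlet or at the end, in percent of the substrate put in, delta

- percentages count the substrate that a species holds: one side product B counts as two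
- the stated concentrations are those of everything mixed, before any reaction; amounts are the same in each set-up
- the feed brings no volume worth counting
- run time (gamma): 10 min

1. With coupling partner, substrate makes intermediate (rate constant ka = 0.0495 L mol⁻¹ s⁻¹); with intermediate it makes side product B (kb = 0.0502 L mol⁻¹ s⁻¹). Its step with second reagent to side product A has the smaller constant 0.00809 L mol⁻¹ s⁻¹ and is set aside in this reckoning. Substrate concentration is a factor in both kept rates, so it cancels from their ratio, leaving intermediate over coupling partner times the selectivity factor S = kb/ka = 1.01, which is frozen here at one.

2. With S at one, and before any drain, the intermediate formed in a closed or dosed flask follows the coupling partner used, however fast substrate arrives. Its curve has a top, F, the family top: coupling partner charge over e times substrate charge, counted as intermediate plus target plus isomer 44.1%. Reaching that top takes 0.376 M of substrate against the charge of 0.35 M, so F stands here as an estimate. Gamma and zeta share this F.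

3. Second reagent drains intermediate into target (kc = 0.00542 L mol⁻¹ s⁻¹). In gamma, with the other concentrations as charged, substrate's half-life by the step with coupling partner alone, 0.56 min, is far shorter than intermediate's by the step with second reagent alone, 7.6 min, so intermediate forms early and then drains. Freezing second reagent at its charge minus the amount for F/2 gives the drain constant λ = 0.0659 min⁻¹.

4. Gamma's intermediate, starting from F, drains for the full time: 22.8%. The tube delta gives the same age: 22.8%. Zeta's intermediate is taken to build evenly over the dose, so its mean age is shorter, 5.00 min against 10 min: 31.7%.

5. The tank epsilon, with residence time τ, is taken to hold substrate near 0.0337 M, the inverse of ka·τ. Coupling partner then stands at half its feed, and intermediate is the coupling partner used, divided by two plus λτ: 22.6%.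

6. The reckoning therefore picks zeta, through a shorter drain and not through a higher F.

The forecast, on grounds other than this reckoning, gave zeta, with 22% for gamma, 31.5% for zeta, 22.5% for epsilon and 22% for delta: “Dosing keeps the substrate low, so far less intermediate is lost to side product B”.

The simulation gives zeta: gamma 23.6%, zeta 31.4%, epsilon 22.5%, delta 23.6%.

    substrate + coupling partner → intermediate (k1 = 0.0495 L mol⁻¹ s⁻¹)
    substrate + second reagent → side product A (k2 = 0.00809 L mol⁻¹ s⁻¹)
    substrate + intermediate → side product B (k3 = 0.0502 L mol⁻¹ s⁻¹)
    second reagent + intermediate → target (k4 = 0.00542 L mol⁻¹ s⁻¹)
    target ⇌ isomer of the product (K5 = 0.17, k5 = 1.59 × 10⁻⁴ s⁻¹)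

At 10.0 min in zeta, substrate is used by coupling partner 1.7 times as fast as by intermediate. The family stands at 46.9% there against 44.5% in gamma, while target is 15.0% in zeta against 20.0% in gamma. For the neighbour of zeta charged with 0.10 M of coupling partner, F gives 10.5%. Computed, that flask ends with 5.35% intermediate and 4.43% target, a family of 9.94%.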